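**Retrosynthetic overview**
- Feature used: the sixteen-carbon bridge leaves ring B at C6 through the benzylic carbon C1', ortho to the diaryl ether carbon C1. C1'–C2' is therefore the one bridge bond that can be replaced by C1'–SO2–C2' with an acidic benzylic flank.
- Grevirobstol B <= (BBr3, H2) 22-membered C1'=C2' alkene <= (SO2 extrusion, ring contraction) 23-membered benzyl alkyl sulfone <= macrocyclic sulfide.
- Sulfide <= acyclic benzylic/primary dibromide. Sulfur is first fixed on C1' with thiourea, and the thiolate then closes the ring at C2'. Dibromide <= diaryl ether aldehyde whose CHO carbon is C1'.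
- Diaryl ether <= Ullmann coupling of the ring A phenol with 2-bromo-3,5-dimethoxybenzaldehyde (ring B). Ring A phenol <= 3,5-dimethoxyphenyl Grignard reagent plus the Weinreb amide of 15-pentadecanolide (C2'–C16'), then deoxygenation and mono-demethylation.
- Ring order: rings A and B are bought. The 23-membered thia-ring forms in step 9; the transient episulfone and the 22-membered ring form in step 11.

Key step: step 11

Remark on the chemistry: ring B is numbered C1 (ether oxygen), C2 and C4 (oxygens), C6 (bridge), and the bridge runs from C1' (on ring B) to C16' (on ring A). The target is achiral. The ring-contracted alkene is drawn E, any Z isomer is carried along, and the sulfoxide, bromosulfone and episulfone are transient mixtures drawn without configuration.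

**Step 1**
Reactants: 1 15-pentadecanolide
Product: 2 15-hydroxy-N-methoxy-N-methylpentadecanamide
Conditions: MeNH(OMe)·HCl (1.5 equiv), i-PrMgCl (3.2 equiv), THF, −20 → 0 °C; 1 M HCl
Reagents that add atoms: N,O-dimethylhydroxylamine hydrochloride, CNOC.Cl
Why: Weinreb amide formation by aminolysis of the unstrained macrolactone with the magnesium amide is effectively irreversible, because the freed alkoxide does not re-close a sixteen-membered ring, and it delivers carbons C2'–C16' with the two chain ends differentiated.

**Step 2**
Reactants: 2 15-hydroxy-N-methoxy-N-methylpentadecanamide; 3 1-bromo-3,5-dimethoxybenzene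
Product: 6 1-(3,5-dimethoxyphenyl)-15-hydroxypentadecan-1-one, via 3,5-dimethoxyphenylmagnesium bromide 4 (not isolated), via magnesium chelate adduct 5 (not isolated)
Conditions: 3 (2.3 equiv), Mg, THF, reflux; then 2, 0 °C → rt; 1 M HCl
Reagents that add atoms: none
Why: Weinreb ketone synthesis, in which the first equivalent of Grignard reagent 4 only deprotonates the hydroxyl group, the second adds to the amide, and chelate 5 persists until the acid quench so that no tertiary alcohol forms.

**Step 3**
Reactants: 6 1-(3,5-dimethoxyphenyl)-15-hydroxypentadecan-1-one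
Product: 8 15-(3,5-dimethoxyphenyl)pentadecan-1-ol, via ketone hydrazone 7 (not isolated)
Conditions: N2H4·H2O, KOH, diethylene glycol, 130 °C, then distil to 195–200 °C
Reagents that add atoms: none
Why: Wolff–Kishner reduction (Huang-Minlon modification) turns the aryl ketone into C16'H2 through base-induced loss of N2 from hydrazone 7, needs no benzylic cation (which the meta methoxy groups would not stabilise), and leaves the primary alcohol and aryl ethers alone.

**Step 4**
Reactants: 8 15-(3,5-dimethoxyphenyl)pentadecan-1-ol
Product: 9 3-(15-hydroxypentadecyl)-5-methoxyphenol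
Conditions: NaSEt (3 equiv), DMF, 130 °C; 1 M HCl
Reagents that add atoms: none
Why: SN2 demethylation by thiolate, in which the two methoxy groups are equivalent and the phenoxide formed after the first cleavage deactivates the ring towards a second, so the reaction should stop at the monophenol.

**Step 5**
Reactants: 10 3,5-dimethoxybenzaldehyde
Product: 11 2-bromo-3,5-dimethoxybenzaldehyde
Conditions: NBS (1.0 equiv), MeCN, 0 °C → rt
Reagents that add atoms: N-bromosuccinimide, O=C1CCC(=O)N1Br
Why: Electrophilic aromatic bromination goes to C2, which is para to one methoxy group, ortho to the other and less crowded than C4 between both, and this places bromine on the future ring B C1 next to the future C1'.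

**Step 6**
Reactants: 9 3-(15-hydroxypentadecyl)-5-methoxyphenol; 11 2-bromo-3,5-dimethoxybenzaldehyde
Product: 12 2-[3-(15-hydroxypentadecyl)-5-methoxyphenoxy]-3,5-dimethoxybenzaldehyde
Conditions: CuI (10 mol %), picolinic acid (20 mol %), K3PO4 (2 equiv), degassed DMSO, 90 °C
Reagents that add atoms: none
Why: Ullmann-type diaryl ether synthesis, in which picolinate-ligated monovalent copper accepts di-ortho-substituted aryl bromides, the ortho formyl group polarises and coordinates at the C1–Br site, and K3PO4 ionises only the phenol so that the primary alcohol stays a spectator.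

**Step 7**
Reactants: 12 2-[3-(15-hydroxypentadecyl)-5-methoxyphenoxy]-3,5-dimethoxybenzaldehyde
Product: 13 15-{3-[2-(hydroxymethyl)-4,6-dimethoxyphenoxy]-5-methoxyphenyl}pentadecan-1-ol
Conditions: NaBH4, THF/MeOH, 0 °C
Reagents that add atoms: none
Why: Borohydride reduction of the aromatic aldehyde gives the C1' benzylic alcohol, and nothing else in the molecule is reducible.

**Step 8**
Reactants: 13 15-{3-[2-(hydroxymethyl)-4,6-dimethoxyphenoxy]-5-methoxyphenyl}pentadecan-1-ol
Product: 14 1-(bromomethyl)-2-[3-(15-bromopentadecyl)-5-methoxyphenoxy]-3,5-dimethoxybenzene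
Conditions: CBr4 (2.6 equiv), PPh3 (2.6 equiv), CH2Cl2, 0 °C → rt
Reagents that add atoms: carbon tetrabromide, BrC(Br)(Br)Br
Why: Appel reaction, in which both alcohols are activated as alkoxyphosphonium ions and displaced by bromide under neutral conditions that spare all ethers, and the benzylic bromide can be handled because its methoxy groups are meta to C1'.

**Step 9**
Reactants: 14 1-(bromomethyl)-2-[3-(15-bromopentadecyl)-5-methoxyphenoxy]-3,5-dimethoxybenzene
Product: 17 macrocyclic benzyl alkyl sulfide (23-membered ring), via benzylic isothiouronium bromide 15 (not isolated), via sodium benzylic thiolate 16 (not isolated)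
Conditions: thiourea (1.0 equiv), THF/EtOH, rt; then syringe-pump addition to NaOH (5 equiv), degassed EtOH/H2O, reflux, final ca. 1 mM
Reagents that add atoms: thiourea, NC(N)=S
Why: Thiourea S-alkylation followed by thiolate SN2 macrocyclisation, in which the soft neutral nucleophile takes only the far more reactive benzylic bromide at room temperature, so that when NaOH unmasks thiolate 16 no benzylic electrophile is left and each molecule holds one sulfur and one primary bromide, which under pseudo-high dilution should close the ring by exo-tet attack at C2' rather than grow chains.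

**Step 10**
Reactants: 17 macrocyclic benzyl alkyl sulfide (23-membered ring)
Product: 19 macrocyclic benzyl alkyl sulfone (23-membered ring), via macrocyclic sulfoxide 17→18: macrocyclic sulfoxide 18 (not isolated)
Conditions: mCPBA (2.3 equiv), NaHCO3, CH2Cl2, 0 °C → rt
Reagents that add atoms: 3-chloroperoxybenzoic acid, OOC(=O)c1cccc(Cl)c1
Why: Stepwise peracid oxidation of sulfur through sulfoxide 18 to the sulfone is much faster at this temperature than any attack on the methoxyarenes.

**Step 11**
Reactants: 19 macrocyclic benzyl alkyl sulfone (23-membered ring)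
Product: 22 (E)-1',2'-didehydro-tri-O-methylgrevirobstol B (22-membered ring), via benzylic alpha-bromosulfone 20 (not isolated), via episulfone 21 (not isolated)
Conditions: KOH/Al2O3 (excess), CBr2F2 (5–10 equiv), t-BuOH/CH2Cl2, 0 °C → rt, closed flask
Reagents that add atoms: none
Why: KOH on alumina removes the more acidic benzylic C1'–H of 19 and the carbanion abstracts bromine from CBr2F2 to give 20; deprotonation at C2' then displaces bromide from C1' to give episulfone 21, which loses SO2 cheletropically and leaves the C1'=C2' bond. This is the Ramberg–Bäcklund reaction with in situ halogenation, a standard way to turn benzyl alkyl sulfones into styrenes and to contract thiacyclophane sulfones. The only ring closed is the transient three-membered one (3-exo-tet); the 22-membered ring arises by contraction of the 23-membered ring in a unimolecular event, so no dilution is needed. No stereocentre survives, since C1' of 20 and both carbons of 21 are transient, and the E alkene expected from a benzylic substrate and any Z isomer lead to the same saturated bridge, as would initial bromination at C2'. The selectivity needed is halogenation at an alpha carbon and not on the electron-rich arenes, and CBr2F2 secures it because it gives up bromine only to carbanions. The CBrF2 anion does collapse to difluorocarbene, but hydroxide and t-BuOH should consume this stabilised carbene faster than it adds to a styrene, and with all three phenols masked as methyl ethers there is no phenoxide to be difluoromethylated.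

**Step 12**
Reactants: 22 (E)-1',2'-didehydro-tri-O-methylgrevirobstol B
Product: 23 tri-O-methylgrevirobstol B
Conditions: H2 (1 atm), 10% Pd/C, EtOAc, rt
Reagents that add atoms: none
Why: Heterogeneous catalytic hydrogenation saturates the disubstituted styrenyl C1'=C2' bond of either isomer, and the molecule has no hydrogenolysable benzylic C–O bond.

**Step 13**
Reactants: 23 tri-O-methylgrevirobstol B
Product: 25 grevirobstol B, via tris(dibromoboryl) ether 24 (not isolated)
Conditions: BBr3 (6 equiv), CH2Cl2, −78 °C → rt; then H2O
Reagents that add atoms: none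
Why: Lewis acid-mediated aryl methyl ether cleavage, in which BBr3 binds each methoxy oxygen and bromide removes the methyl group by SN2, the diaryl ether has no sp3 carbon to lose, and hydrolysis of 24 frees the three phenols.

**Compound list**
1 | 15-pentadecanolide | O=C1CCCCCCCCCCCCCCO1 | starting material
2 | 15-hydroxy-N-methoxy-N-methylpentadecanamide | CON(C)C(=O)CCCCCCCCCCCCCCO | intermediate
3 | 1-bromo-3,5-dimethoxybenzene | COc1cc(Br)cc(OC)c1 | starting material
4 | 3,5-dimethoxyphenylmagnesium bromide | COc1cc([Mg]Br)cc(OC)c1 | intermediate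
5 | bis(bromomagnesium) tetrahedral adduct of 4 and 2 (chelated C1 alkoxide, C15 alkoxide) | COc1cc(cc(OC)c1)C(O[Mg]Br)(N(C)OC)CCCCCCCCCCCCCCO[Mg]Br | intermediate
6 | 1-(3,5-dimethoxyphenyl)-15-hydroxypentadecan-1-one | COc1cc(cc(OC)c1)C(=O)CCCCCCCCCCCCCCO | intermediate
7 | hydrazone of 6 | COc1cc(cc(OC)c1)C(=NN)CCCCCCCCCCCCCCO | intermediate
8 | 15-(3,5-dimethoxyphenyl)pentadecan-1-ol | COc1cc(CCCCCCCCCCCCCCCO)cc(OC)c1 | intermediate
9 | 3-(15-hydroxypentadecyl)-5-methoxyphenol | COc1cc(O)cc(CCCCCCCCCCCCCCCO)c1 | intermediate
10 | 3,5-dimethoxybenzaldehyde | COc1cc(C=O)cc(OC)c1 | starting material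
11 | 2-bromo-3,5-dimethoxybenzaldehyde | COc1cc(C=O)c(Br)c(OC)c1 | intermediate
12 | 2-[3-(15-hydroxypentadecyl)-5-methoxyphenoxy]-3,5-dimethoxybenzaldehyde | COc1cc(CCCCCCCCCCCCCCCO)cc(c1)Oc1c(OC)cc(OC)cc1C=O | intermediate
13 | 15-{3-[2-(hydroxymethyl)-4,6-dimethoxyphenoxy]-5-methoxyphenyl}pentadecan-1-ol | COc1cc(CCCCCCCCCCCCCCCO)cc(c1)Oc1c(OC)cc(OC)cc1CO | intermediate
14 | 1-(bromomethyl)-2-[3-(15-bromopentadecyl)-5-methoxyphenoxy]-3,5-dimethoxybenzene | COc1cc(CCCCCCCCCCCCCCCBr)cc(c1)Oc1c(OC)cc(OC)cc1CBr | intermediate
15 | S-{2-[3-(15-bromopentadecyl)-5-methoxyphenoxy]-3,5-dimethoxybenzyl}isothiouronium bromide | COc1cc(CCCCCCCCCCCCCCCBr)cc(c1)Oc1c(OC)cc(OC)cc1CSC(N)=[NH2+].[Br-] | intermediate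
16 | sodium {2-[3-(15-bromopentadecyl)-5-methoxyphenoxy]-3,5-dimethoxyphenyl}methanethiolate | COc1cc(CCCCCCCCCCCCCCCBr)cc(c1)Oc1c(OC)cc(OC)cc1C[S-].[Na+] | intermediate
17 | 23-membered macrocyclic sulfide, S between C1'H2 and C2'H2, three OMe | COc1cc2cc(c1)Oc1c(OC)cc(OC)cc1CSCCCCCCCCCCCCCCC2 | intermediate
18 | corresponding macrocyclic sulfoxide (racemic at sulfur) | COc1cc2cc(c1)Oc1c(OC)cc(OC)cc1CS(=O)CCCCCCCCCCCCCCC2 | intermediate
19 | 23-membered macrocyclic benzyl alkyl sulfone | COc1cc2cc(c1)Oc1c(OC)cc(OC)cc1CS(=O)(=O)CCCCCCCCCCCCCCC2 | intermediate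
20 | C1'-bromo macrocyclic sulfone (racemic) | COc1cc2cc(c1)Oc1c(OC)cc(OC)cc1C(Br)S(=O)(=O)CCCCCCCCCCCCCCC2 | intermediate
21 | episulfone (thiirane 1,1-dioxide across C1' and C2', mixture of isomers) | COc1cc2cc(c1)Oc1c(OC)cc(OC)cc1C3C(CCCCCCCCCCCCCC2)S3(=O)=O | intermediate
22 | (E)-1',2'-didehydro-tri-O-methylgrevirobstol B | COc1cc2cc(c1)Oc1c(OC)cc(OC)cc1/C=C/CCCCCCCCCCCCCC2 | intermediate
23 | tri-O-methylgrevirobstol B | COc1cc2cc(c1)Oc1c(OC)cc(OC)cc1CCCCCCCCCCCCCCCC2 | intermediate
24 | tris(dibromoboryl) ether of grevirobstol B | BrB(Br)Oc1cc2cc(c1)Oc1c(OB(Br)Br)cc(OB(Br)Br)cc1CCCCCCCCCCCCCCCC2 | intermediate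
25 | grevirobstol B | Oc1cc2cc(c1)Oc1c(O)cc(O)cc1CCCCCCCCCCCCCCCC2 | target

**Step count**
- Total step count: 13.
- Longest linear sequence: 12 (steps 1–4 and 6–13).

**Steps most likely to fail**

1. Step 11 (ring contraction).
   - What may go wrong: the remaining C1'–H of the monobrominated sulfone is more acidic than the C2'–H that has to be removed. A second bromination can therefore outrun episulfone closure, and deprotonation on the unactivated alkyl side can stall on the solid base.
   - Fallback: form the same C1'=C2' bond by intramolecular Wittig olefination, without sulfur. The fallback sets out from aldehyde 12. I2, PPh3 and imidazole in CH2Cl2 at 0 °C convert the primary alcohol into the omega-iodo aldehyde F1. PPh3 in MeCN at reflux gives the phosphonium iodide F2. Slow addition of F2 to KOt-Bu in THF at high dilution generates the ylide F3, which closes on the ring B aldehyde to the (Z)-alkene F4. Hydrogenation under the conditions of step 12 brings the material back to the route at 23.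

2. Step 9 (thia-macrocyclisation).
   - What may go wrong: closure on an unactivated primary bromide is slow, so intermolecular S-alkylation and air oxidation of the thiolate to disulfide can compete. Thiourea may also fail to distinguish the two bromides completely.
   - Fallback: exchange the roles of the two ends, so that a chain-end thiolate closes on the much faster benzylic electrophile. The fallback sets out from aldehyde 12, in which C1' is still masked. A Mitsunobu reaction with thioacetic acid (PPh3, DIAD, THF, 0 °C) gives the thioacetate aldehyde F5. NaBH4 in THF/EtOH at −20 °C reduces only the aldehyde, to the thioacetate benzylic alcohol F6. CBr4/PPh3 then gives the thioacetate benzylic bromide F7. Slow addition of F7 to K2CO3 in degassed MeOH/THF removes the acetyl group, and the potassium thiolate F8 closes at C1'. The fallback comes back to the route at sulfide 17.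

3. Step 6 (diaryl ether).
   - What may go wrong: the C–Br bond lies between CHO and OMe and para to a donor. Copper insertion may therefore be slow enough for protodebromination, aldehyde degradation or O-arylation of the primary alcohol to take over.
   - Fallback: a metal-free addition–elimination. The fallback sets out from 10, which Selectfluor in MeCN fluorinates at C2 to 2-fluoro-3,5-dimethoxybenzaldehyde F9. Phenol 9 and F9 with K2CO3 in DMF at 120 °C undergo SNAr, activated by the ortho formyl group. The fallback comes back to the route at 12.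

**Further compounds**
F1 | step 11 | 2-[3-(15-iodopentadecyl)-5-methoxyphenoxy]-3,5-dimethoxybenzaldehyde | COc1cc(CCCCCCCCCCCCCCCI)cc(c1)Oc1c(OC)cc(OC)cc1C=O
F2 | step 11 | {15-[3-(2-formyl-4,6-dimethoxyphenoxy)-5-methoxyphenyl]pentadecyl}triphenylphosphonium iodide | COc1cc(CCCCCCCCCCCCCCC[P+](c2ccccc2)(c2ccccc2)c2ccccc2)cc(c1)Oc1c(OC)cc(OC)cc1C=O.[I-]
F3 | step 11 | phosphonium ylide derived from F2 | COc1cc(CCCCCCCCCCCCCCC=P(c2ccccc2)(c2ccccc2)c2ccccc2)cc(c1)Oc1c(OC)cc(OC)cc1C=O
F4 | step 11 | (Z)-1',2'-didehydro-tri-O-methylgrevirobstol B | COc1cc2cc(c1)Oc1c(OC)cc(OC)cc1/C=C\CCCCCCCCCCCCCC2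
F5 | step 9 | S-{15-[3-(2-formyl-4,6-dimethoxyphenoxy)-5-methoxyphenyl]pentadecyl} thioacetate | COc1cc(CCCCCCCCCCCCCCCSC(C)=O)cc(c1)Oc1c(OC)cc(OC)cc1C=O
F6 | step 9 | S-(15-{3-[2-(hydroxymethyl)-4,6-dimethoxyphenoxy]-5-methoxyphenyl}pentadecyl) thioacetate | COc1cc(CCCCCCCCCCCCCCCSC(C)=O)cc(c1)Oc1c(OC)cc(OC)cc1CO
F7 | step 9 | S-(15-{3-[2-(bromomethyl)-4,6-dimethoxyphenoxy]-5-methoxyphenyl}pentadecyl) thioacetate | COc1cc(CCCCCCCCCCCCCCCSC(C)=O)cc(c1)Oc1c(OC)cc(OC)cc1CBr
F8 | step 9 | potassium 15-{3-[2-(bromomethyl)-4,6-dimethoxyphenoxy]-5-methoxyphenyl}pentadecane-1-thiolate | COc1cc(CCCCCCCCCCCCCCC[S-])cc(c1)Oc1c(OC)cc(OC)cc1CBr.[K+]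
F9 | step 6 | 2-fluoro-3,5-dimethoxybenzaldehyde | COc1cc(C=O)c(F)c(OC)c1
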